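**Compound numbering used throughout:** 1 3,4,5-trimethoxyphenol; 2 aryl methyl ketone; 3 dihydroxy ketone; 4 3,4-dimethoxybenzyl chloride; 5 mono-benzyl ether; 6 silyl ether; 7 trifluoromethyl diketone; 8 diazoketone; 9 silylated flavanone; 10 target.

## Analysis of the target

Compound 10 is (2S)-2-(3,4-dimethoxyphenyl)-5-hydroxy-6,7-dimethoxychroman-4-one, a flavanone. Ring A is aromatic and carries oxygen at C5, C6 and C7, ring C is the pyranone, and ring B is a 3,4-dimethoxyphenyl group on C2. C2 is the only stereocentre and is S; there is no second centre to relay from, so it must be set by a reagent or catalyst. C2 is benzylic, bound to O1 and β to the C4 ketone, so base can open ring C by a retro-oxa-Michael reaction to the 2'-hydroxychalcone and erase the configuration. The C5 hydroxyl is hydrogen-bonded to C4=O and has to end up free while the C6 and C7 oxygens stay methylated. Ring A is very electron-rich and does not tolerate strong oxidants, so the difficulty is to create one isolated stereocentre and keep it through the last steps. The route rests on the position of C2 between O1 and ring B: if C2–C3 is the last ring bond made, C2 is the methylene of an achiral benzyl aryl ether, and its two enantiotopic C–H bonds are activated by both the oxygen and the electron-rich aryl group toward an electrophilic carbon at C3.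

## Retrosynthetic reasoning

**10 from 9 (O–Si).** The C5 hydroxyl is masked as a triisopropylsilyl ether in 9. A silyl group can be removed by fluoride in a buffered, non-basic medium, which leaves C2 untouched. The forward step only has to cleave O–Si without opening ring C.

**9 from 8 (C2–C3).** This is the central disconnection. Cutting C2–C3 turns ring C into an aryl ketone with a one-carbon carbene precursor at C3 and a 3,4-dimethoxybenzyl ether on the oxygen that becomes O1. Cutting O1–C2 or C4–C4a instead would require a preformed stereocentre or would leave C2 planar. The C2–C3 cut lets an achiral, open precursor 8 deliver the ring and the stereocentre in one catalytic event, and ring B enters as a simple benzyl group. The forward reaction must insert into one of two enantiotopic C–H bonds, form a six-membered ring, and not react at the ether oxygen.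

**8 from 7 and 6 (C=N2).** The diazo group of 8 is traced to the methyl ketone 6 by way of its trifluoroacetyl derivative 7, which makes the α-carbon acidic enough for diazo transfer under a mild amine base. The two carbons of the acetyl group become C4 and C3, so no one-carbon homologation is needed.

**6 from 5 (O–Si).** The silyl group is put on the last free phenol of 5. It is placed after the benzyl ether so that the more hindered, chelated hydroxyl is the only one left.

**5 from 3 and 4 (O–CH2).** The benzyl ether bond is cut to the dihydroxy ketone 3 and the benzylic chloride 4. The two hydroxyls of 3 differ: one has a free ring position beside it, the other sits between the acetyl and a methoxy group. The forward alkylation has to take the first and leave the second.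

**3 from 2 (O–CH3).** The hydroxyl that becomes the C5 oxygen is freed from its methyl ether in 2. Only this methoxy group lies ortho to the ketone, so a Lewis acid that needs two-point binding can single it out. This is how the C5 oxygen is distinguished from those at C6 and C7.

**2 from 1 (aryl C–acetyl).** The acetyl group is removed to give the symmetric phenol 1. Its two open ring positions are equivalent and both ortho to the hydroxyl, so acylation can give only one ketone, and the hydroxyl of 1 ends up as O1.

## Alternatives that were turned down

**Alternative 1:** Ring C is cut at C4a–C4, C4–C3 and O1–C2 around a one-carbon carbonyl unit. The pieces are the iodophenol 2-iodo-3,4,5-trimethoxyphenol A2 and the alkyne 4-ethynyl-1,2-dimethoxybenzene A3.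
- **Forward key step:** a carbonylative Sonogashira coupling of A2 with A3 under PdCl2(PPh3)2 in a secondary amine, followed by 6-endo closure of the phenol onto the ynone, gives the flavone 2-(3,4-dimethoxyphenyl)-5,6,7-trimethoxy-4H-chromen-4-one A1.
- **For:** it is the most convergent option, makes three bonds in one step, needs no protecting groups, and is shorter on paper than the chosen route. The alkyne A3 is a simple building block.
- **Against:** A1 is flat, so C2 must still be set by an enantioselective reduction of the C2–C3 double bond. That reduction passes through an enolate β to an aryloxy leaving group, which invites ring opening and over-reduction. The C5 methyl ether must also still be removed. The iodide of A2 is flanked on both sides, and 5-exo closure to an aurone competes with the wanted ring closure.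
- **Comparison:** Alternative 1 is stronger in convergence and in the reliability of ring formation. The chosen strategy instead sets C2 in the ring-forming step and differentiates the C5 oxygen early.

**Alternative 2:** Ring A is built rather than bought, by cutting C8–C8a and C4a–C5.
- **Forward key step:** the chlorocyclobutenone 4-chloro-2,3-dimethoxycyclobut-2-en-1-one A5 and the enantiopure stannane (2S,4S)-4-(tert-butyldimethylsilyloxy)-2-(3,4-dimethoxyphenyl)-6-(tributylstannyl)-3,4-dihydro-2H-pyran A6 undergo Stille coupling with PdCl2(PhCN)2 and tri(2-furyl)phosphine. Heating opens the four-membered ring to a dienylketene, which closes by 6π electrocyclisation to the 2,4-cis phenol (2S,4S)-4-(tert-butyldimethylsilyloxy)-2-(3,4-dimethoxyphenyl)-6,7-dimethoxychroman-5-ol A4.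
- **For:** the substitution pattern of ring A is fixed without ambiguity by the two methoxy groups of A5, and the C5 hydroxyl of A4 appears free and already distinct from them. On this point it is stronger than the chosen route, which relies on a selective demethylation and a selective alkylation.
- **Against:** A6 needs its own multi-step asymmetric synthesis, and stoichiometric tin is used. The C4 carbinol of A4 must afterwards be deprotected and oxidised next to a free, electron-rich phenol. Ring A with the correct oxygen pattern is commercially available as 1, so building it from A5 is poor step economy.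
- **Comparison:** the chosen strategy is several steps shorter and uses the bought arene.

**Alternative 3:** Ring C is cut at C8a–O1.
- **Forward key step:** the carbinol (1S)-2-[2-(6-bromo-2,3,4-trimethoxyphenyl)-1,3-dithian-2-yl]-1-(3,4-dimethoxyphenyl)ethanol A8 is cyclised by an Ullmann-type O-arylation with CuI, a phenanthroline ligand and Cs2CO3. The product is the dithioketal (2S)-2-(3,4-dimethoxyphenyl)-5,6,7-trimethoxychroman-4-one trimethylene dithioketal A7.
- **For:** C2 comes from a well-understood asymmetric source and is not touched in the ring closure, because the bond formed is aryl–O. The dithiane blocks β-elimination. In predictability of absolute configuration this alternative is stronger than the chosen route.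
- **Against:** assembling A8 requires a dithiane anion next to an aryl bromide, where halogen–metal exchange competes. The bromide is electron-rich and ortho to a quaternary carbon, which is a poor case for copper insertion. The dithioketal of A7 must then be removed from an oxidisable arene, and the C5 methyl ether of A7 must be cleaved.
- **Comparison:** the chosen strategy is shorter and catalytic in the stereo-defining step, at the price of a less certain selectivity.

Key step: step 7

Remark: the hand of the catalyst is not assigned in advance; the enantiomer of Rh2(PTTL)4 (dirhodium tetrakis[N-phthaloyl-tert-leucinate]) that favours the 2S product is used.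

## Route

Step 1
Reactants: 1 3,4,5-trimethoxyphenol
Product: 2 1-(6-hydroxy-2,3,4-trimethoxyphenyl)ethanone
Conditions: AcOH, BF3·OEt2, 90 °C; H2O work-up
Reagents that add atoms: acetic acid, CC(=O)O
Why: Friedel–Crafts acylation (O-acetylation and Fries-type migration are a possible path) of a symmetric, electron-rich phenol; the two open positions are equivalent and ortho to the hydroxyl, so only one ketone can form, and boron chelation of the product should hold back a second acylation.

Step 2
Reactants: 2 1-(6-hydroxy-2,3,4-trimethoxyphenyl)ethanone
Product: 3 1-(2,6-dihydroxy-3,4-dimethoxyphenyl)ethanone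
Conditions: BCl3 (about 2 equiv), CH2Cl2, −78 to 0 °C; H2O
Reagents that add atoms: none
Why: Chelation-directed Lewis acid cleavage of an aryl methyl ether: boron bridges the ketone oxygen and the ortho methoxy oxygen, and chloride removes that methyl group, while the two methoxy groups out of reach of the carbonyl should stay; low temperature and limited reagent guard against a second cleavage.

Step 3
Reactants: 3 1-(2,6-dihydroxy-3,4-dimethoxyphenyl)ethanone; 4 4-(chloromethyl)-1,2-dimethoxybenzene
Product: 5 1-[6-[(3,4-dimethoxyphenyl)methoxy]-2-hydroxy-3,4-dimethoxyphenyl]ethanone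
Conditions: K2CO3, acetone, 50 °C (1.05 equiv of 4)
Reagents that add atoms: none
Why: Williamson ether synthesis under kinetic control: the hydroxyl beside the free ring position is open on one flank, whereas the other is wedged between acetyl and methoxy groups and stays chelated to the ketone; after one alkylation the remaining chelated hydroxyl is a poor nucleophile, so dialkylation should be slow.

Step 4
Reactants: 5 1-[6-[(3,4-dimethoxyphenyl)methoxy]-2-hydroxy-3,4-dimethoxyphenyl]ethanone
Product: 6 1-[6-[(3,4-dimethoxyphenyl)methoxy]-3,4-dimethoxy-2-(triisopropylsilyloxy)phenyl]ethanone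
Conditions: iPr3SiOTf, 2,6-lutidine, CH2Cl2, 0 °C to rt
Reagents that add atoms: triisopropylsilyl trifluoromethanesulfonate, CC(C)[Si](OS(=O)(=O)C(F)(F)F)(C(C)C)C(C)C
Why: O-silylation of a hindered, hydrogen-bonded phenol; the reactivity of a silyl triflate is needed to break the chelate, and 2,6-lutidine is too weak a base to enolise the methyl ketone, so silylation on the phenol oxygen is expected.

Step 5
Reactants: 6 1-[6-[(3,4-dimethoxyphenyl)methoxy]-3,4-dimethoxy-2-(triisopropylsilyloxy)phenyl]ethanone
Product: 7 1-[6-[(3,4-dimethoxyphenyl)methoxy]-3,4-dimethoxy-2-(triisopropylsilyloxy)phenyl]-4,4,4-trifluorobutane-1,3-dione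
Conditions: LiN(SiMe3)2, THF, −78 °C; CF3CO2CH2CF3; cold 0.5 M HCl work-up; crude used at once
Reagents that add atoms: 2,2,2-trifluoroethyl trifluoroacetate, O=C(OCC(F)(F)F)C(F)(F)F
Why: Crossed Claisen condensation: the ketone has a single enolisable side, its lithium enolate is acylated on carbon by the activated ester, and the acidic diketone is held as its enolate, which stops further reaction; −78 °C is kept to prevent silyl transfer from the aryl oxygen to the enolate oxygen.

Step 6
Reactants: 7 1-[6-[(3,4-dimethoxyphenyl)methoxy]-3,4-dimethoxy-2-(triisopropylsilyloxy)phenyl]-4,4,4-trifluorobutane-1,3-dione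
Product: 8 2-diazo-1-[6-[(3,4-dimethoxyphenyl)methoxy]-3,4-dimethoxy-2-(triisopropylsilyloxy)phenyl]ethanone
Conditions: 4-AcNHC6H4SO2N3, Et3N, H2O (1 equiv), MeCN, rt; by-product removed by filtration and chromatography, no alkaline wash
Reagents that add atoms: 4-acetamidobenzenesulfonyl azide, CC(=O)Nc1ccc(S(=O)(=O)N=[N+]=[N-])cc1
Why: Detrifluoroacetylative Regitz-type diazo transfer: the diketone enolate attacks the terminal azide nitrogen and the adduct fragments with transfer of the trifluoroacetyl group to the sulfonamide nitrogen, leaving the diazomethyl ketone; the amine base is mild enough for the aryl silyl ether and the benzyl ether.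

Step 7
Reactants: 8 2-diazo-1-[6-[(3,4-dimethoxyphenyl)methoxy]-3,4-dimethoxy-2-(triisopropylsilyloxy)phenyl]ethanone
Product: 9 (2S)-2-(3,4-dimethoxyphenyl)-6,7-dimethoxy-5-(triisopropylsilyloxy)chroman-4-one
Conditions: Rh2(PTTL)4 (2 mol %, antipode giving (2S)-9), toluene, 4 Å MS, 0 °C, slow addition of 8
Reagents that add atoms: none
Why: Rh2(PTTL)4 takes up the diazo carbon at an axial site and, after loss of dinitrogen, leaves an electrophilic carbene on divalent rhodium at the future C3. The carbene carbon then draws hydride character from one benzylic C–H bond of the ortho 3,4-dimethoxybenzyl ether while the C2–C3 bond forms in the same three-centre transition state, and the catalyst is released. The closest known reaction type is the intramolecular C–H insertion of ortho-alkoxyaryl diazomethyl ketones to 2-substituted chroman-4-ones under chiral dirhodium tetracarboxylates. Ring C closes by a 1,6-insertion that makes a six-membered ring (carbene carbon, C4, C4a, C8a, O1, C2); the usual five-membered mode is not available because that position is the ether oxygen. C2 is the only new stereocentre and is set by the catalyst alone, whose four phthalimido groups form a chiral pocket around the carbene and present one of the two enantiotopic hydrogens. The step needs chemoselectivity for insertion over attack of the ether oxygen on the carbene, which would give an oxonium ylide and then a Stevens 1,2-benzyl shift to a 2-benzylbenzofuran-3-one; the double activation of the C–H bond by O1 and the electron-rich ring, a non-polar solvent, low temperature and slow addition are meant to secure it. The bulky triisopropylsilyl ether keeps the carbene on the benzyl ether side, shields its own oxygen and has no C–H bond at a favourable ring size.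

Step 8
Reactants: 9 (2S)-2-(3,4-dimethoxyphenyl)-6,7-dimethoxy-5-(triisopropylsilyloxy)chroman-4-one
Product: 10 (2S)-2-(3,4-dimethoxyphenyl)-5-hydroxy-6,7-dimethoxychroman-4-one
Conditions: HF·pyridine, pyridine, THF, 0 °C
Reagents that add atoms: none
Why: Fluoride cleavage of an aryl silyl ether, driven by the strength of the Si–F bond; the buffered, non-basic medium avoids the base-triggered retro-oxa-Michael opening by which flavanones racemise, so the C2 configuration set in step 7 should be carried into the target.

## Compound list

1 | 3,4,5-trimethoxyphenol | COc1cc(O)cc(OC)c1OC | starting material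
2 | 1-(6-hydroxy-2,3,4-trimethoxyphenyl)ethanone | CC(=O)c1c(O)cc(OC)c(OC)c1OC | intermediate
3 | 1-(2,6-dihydroxy-3,4-dimethoxyphenyl)ethanone | CC(=O)c1c(O)cc(OC)c(OC)c1O | intermediate
4 | 4-(chloromethyl)-1,2-dimethoxybenzene | COc1ccc(CCl)cc1OC | starting material
5 | 1-[6-[(3,4-dimethoxyphenyl)methoxy]-2-hydroxy-3,4-dimethoxyphenyl]ethanone | CC(=O)c1c(OCc2ccc(OC)c(OC)c2)cc(OC)c(OC)c1O | intermediate
6 | 1-[6-[(3,4-dimethoxyphenyl)methoxy]-3,4-dimethoxy-2-(triisopropylsilyloxy)phenyl]ethanone | CC(=O)c1c(OCc2ccc(OC)c(OC)c2)cc(OC)c(OC)c1O[Si](C(C)C)(C(C)C)C(C)C | intermediate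
7 | 1-[6-[(3,4-dimethoxyphenyl)methoxy]-3,4-dimethoxy-2-(triisopropylsilyloxy)phenyl]-4,4,4-trifluorobutane-1,3-dione | O=C(CC(=O)C(F)(F)F)c1c(OCc2ccc(OC)c(OC)c2)cc(OC)c(OC)c1O[Si](C(C)C)(C(C)C)C(C)C | intermediate
8 | 2-diazo-1-[6-[(3,4-dimethoxyphenyl)methoxy]-3,4-dimethoxy-2-(triisopropylsilyloxy)phenyl]ethanone | COc1ccc(COc2cc(OC)c(OC)c(O[Si](C(C)C)(C(C)C)C(C)C)c2C(=O)C=[N+]=[N-])cc1OC | intermediate
9 | (2S)-2-(3,4-dimethoxyphenyl)-6,7-dimethoxy-5-(triisopropylsilyloxy)chroman-4-one | COc1ccc([C@@H]2CC(=O)c3c(cc(OC)c(OC)c3O[Si](C(C)C)(C(C)C)C(C)C)O2)cc1OC | intermediate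
10 | (2S)-2-(3,4-dimethoxyphenyl)-5-hydroxy-6,7-dimethoxychroman-4-one | COc1ccc([C@@H]2CC(=O)c3c(cc(OC)c(OC)c3O)O2)cc1OC | target

## Step count and least certain steps

Total step count: 8. Longest linear sequence: 8 steps, from 1 to 10; compound 4 enters at step 3.

**Step 7 (key step).**
- **What may go wrong:** attack of the benzyl ether oxygen on the carbene followed by 1,2-migration of the electron-rich benzyl group; hydride abstraction from the benzylic position without ring closure, which ends in loss of the benzyl group; or weak discrimination between the two enantiotopic hydrogens. All three are plausible because the acceptor-only carbene is very electrophilic and the 3,4-dimethoxybenzyl group stabilises both a benzylic radical and a benzylic cation.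
- **Fallback:** it sets out from 2, abandons the carbene and comes back to the route at 10. Condensation of 2 with N,N-dimethylformamide dimethyl acetal would give (E)-3-(dimethylamino)-1-(6-hydroxy-2,3,4-trimethoxyphenyl)prop-2-en-1-one F1, which aqueous acid should close to 5,6,7-trimethoxy-4H-chromen-4-one F2. An enantioselective Hayashi–Miyaura-type conjugate addition of (3,4-dimethoxyphenyl)boronic acid to F2, with Pd(OCOCF3)2 and a chiral pyridine-oxazoline ligand or with [Rh(OH)(cod)]2 and a chiral diene, should give (2S)-2-(3,4-dimethoxyphenyl)-5,6,7-trimethoxychroman-4-one F3. BCl3 in CH2Cl2 at low temperature should then cleave only the C5 methoxy group, which is chelated to C4=O, and deliver 10.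

**Step 3.**
- **What may go wrong:** poor site selectivity in the alkylation, that is, reaction at the hindered oxygen or at both oxygens. The two phenols differ only in their flanking groups, and both are ortho to the ketone.
- **Fallback:** it sets out from 2 and comes back at 6, fixing the positions by order of events instead of by selectivity. Acetylation of 2 (Ac2O, pyridine) would give 2-acetyl-3,4,5-trimethoxyphenyl acetate F4. BCl3 should cleave the only methoxy group ortho to the ketone and give 2-acetyl-3-hydroxy-4,5-dimethoxyphenyl acetate F5. Silylation with iPr3SiOTf and 2,6-lutidine would give 2-acetyl-4,5-dimethoxy-3-(triisopropylsilyloxy)phenyl acetate F6. Ammonia in methanol at 0 °C should remove the aryl acetate and leave 1-[6-hydroxy-3,4-dimethoxy-2-(triisopropylsilyloxy)phenyl]ethanone F7. Alkylation of F7 with 4 and K2CO3 in acetone then gives 6.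

**Step 5.**
- **What may go wrong:** transfer of the silyl group from the neighbouring aryl oxygen to the enolate oxygen, or acylation on oxygen instead of carbon. The ketone is twisted out of the ring plane by its two ortho substituents, and the enolate oxygen lies close to silicon.
- **Fallback:** it sets out from 6 and comes back at 8 without a metal enolate. Soft enolisation of 6 with Me3SiOTf and Et3N would give the enol ether [1-[6-[(3,4-dimethoxyphenyl)methoxy]-3,4-dimethoxy-2-(triisopropylsilyloxy)phenyl]ethenyl]oxy-trimethylsilane F8. N-Bromosuccinimide in THF at −78 °C should convert F8 into 2-bromo-1-[6-[(3,4-dimethoxyphenyl)methoxy]-3,4-dimethoxy-2-(triisopropylsilyloxy)phenyl]ethanone F9. Treatment of F9 with N,N'-ditosylhydrazine and DBU in THF at 0 °C, by N-alkylation and loss of two sulfinate groups, should give 8.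

## Further compounds

F1 | step 7 | (E)-3-(dimethylamino)-1-(6-hydroxy-2,3,4-trimethoxyphenyl)prop-2-en-1-one | CN(C)/C=C/C(=O)c1c(O)cc(OC)c(OC)c1OC
F2 | step 7 | 5,6,7-trimethoxy-4H-chromen-4-one | COc1cc2occc(=O)c2c(OC)c1OC
F3 | step 7 | (2S)-2-(3,4-dimethoxyphenyl)-5,6,7-trimethoxychroman-4-one | COc1ccc([C@@H]2CC(=O)c3c(OC)c(OC)c(OC)cc3O2)cc1OC
F4 | step 3 | 2-acetyl-3,4,5-trimethoxyphenyl acetate | CC(=O)Oc1cc(OC)c(OC)c(OC)c1C(C)=O
F5 | step 3 | 2-acetyl-3-hydroxy-4,5-dimethoxyphenyl acetate | CC(=O)Oc1cc(OC)c(OC)c(O)c1C(C)=O
F6 | step 3 | 2-acetyl-4,5-dimethoxy-3-(triisopropylsilyloxy)phenyl acetate | CC(=O)Oc1cc(OC)c(OC)c(O[Si](C(C)C)(C(C)C)C(C)C)c1C(C)=O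
F7 | step 3 | 1-[6-hydroxy-3,4-dimethoxy-2-(triisopropylsilyloxy)phenyl]ethanone | CC(=O)c1c(O)cc(OC)c(OC)c1O[Si](C(C)C)(C(C)C)C(C)C
F8 | step 5 | [1-[6-[(3,4-dimethoxyphenyl)methoxy]-3,4-dimethoxy-2-(triisopropylsilyloxy)phenyl]ethenyl]oxy-trimethylsilane | C=C(O[Si](C)(C)C)c1c(OCc2ccc(OC)c(OC)c2)cc(OC)c(OC)c1O[Si](C(C)C)(C(C)C)C(C)C
F9 | step 5 | 2-bromo-1-[6-[(3,4-dimethoxyphenyl)methoxy]-3,4-dimethoxy-2-(triisopropylsilyloxy)phenyl]ethanone | O=C(CBr)c1c(OCc2ccc(OC)c(OC)c2)cc(OC)c(OC)c1O[Si](C(C)C)(C(C)C)C(C)C
A1 | alternative 1 | 2-(3,4-dimethoxyphenyl)-5,6,7-trimethoxy-4H-chromen-4-one | COc1ccc(-c2cc(=O)c3c(OC)c(OC)c(OC)cc3o2)cc1OC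
A2 | alternative 1 | 2-iodo-3,4,5-trimethoxyphenol | COc1cc(O)c(I)c(OC)c1OC
A3 | alternative 1 | 4-ethynyl-1,2-dimethoxybenzene | COc1ccc(C#C)cc1OC
A4 | alternative 2 | (2S,4S)-4-(tert-butyldimethylsilyloxy)-2-(3,4-dimethoxyphenyl)-6,7-dimethoxychroman-5-ol (2,4-cis) | COc1ccc([C@@H]2C[C@H](O[Si](C)(C)C(C)(C)C)c3c(cc(OC)c(OC)c3O)O2)cc1OC
A5 | alternative 2 | 4-chloro-2,3-dimethoxycyclobut-2-en-1-one | COC1=C(OC)C(Cl)C1=O
A6 | alternative 2 | (2S,4S)-4-(tert-butyldimethylsilyloxy)-2-(3,4-dimethoxyphenyl)-6-(tributylstannyl)-3,4-dihydro-2H-pyran | COc1ccc([C@@H]2C[C@H](O[Si](C)(C)C(C)(C)C)C=C([Sn](CCCC)(CCCC)CCCC)O2)cc1OC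
A7 | alternative 3 | (2S)-2-(3,4-dimethoxyphenyl)-5,6,7-trimethoxychroman-4-one trimethylene dithioketal | COc1ccc([C@@H]2CC3(SCCCS3)c3c(cc(OC)c(OC)c3OC)O2)cc1OC
A8 | alternative 3 | (1S)-2-[2-(6-bromo-2,3,4-trimethoxyphenyl)-1,3-dithian-2-yl]-1-(3,4-dimethoxyphenyl)ethanol | COc1ccc([C@@H](O)CC2(SCCCS2)c2c(Br)cc(OC)c(OC)c2OC)cc1OC
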